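Abbreviations in compound names: TIPS = tri(propan-2-yl)silyl, PMB = (4-methoxyphenyl)methyl, TBS = tert-butyldimethylsilyl, TES = triethylsilyl, pin = pinacolato, Tf = trifluoromethanesulfonyl. Ten-membered compounds 18–25 are named with the target numbering fixed below.

## Analysis of the target

Target 25 is a ten-membered carbocycle of the germacrane type. The ring is numbered C1 (alkene CH), C2, C3 (angelate carbinol), C4 (epoxide carbon with methyl), C5 (epoxide CH), C6 (acetate carbinol), C7 (isopropyl CH), C8, C9 and C10 (methyl-bearing alkene carbon). It carries an E trisubstituted C1=C10 alkene, a trans C4,C5 epoxide and five contiguous stereocentres, 3S,4R,5R,6S,7S. When C3–H and C6–H eclipse the plane of the former C4=C5 alkene, both ester oxygens and the epoxide oxygen lie on the same, open face of the ring. The angelate isomerises easily to the tiglate, and the epoxide sits between two oxygenated carbons. The E,E-cyclodeca-1,5-diene intermediates cyclise transannularly under acid and undergo Cope rearrangement on heating. The difficulty is to close a medium ring with two defined trisubstituted alkenes and to relate C3 to C6 and C7 across it. The strategy rests on one feature: once the epoxide is read as an E C4=C5 alkene, C2–C3 is the central bond of the hexa-1,5-diene C10=C1–C2–C3–C4=C5. That is the retron of an oxy-Cope shift that opens the C5–C10 bond of a cyclohexane already holding C6 and C7.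

## Retrosynthetic reasoning

**25 to 24.** The C6 acetate is cut last. Acetylation is the mildest step of the endgame, and a free C6 hydroxyl is wanted one step earlier as the directing group.

**24 to 23.** The two C–O bonds of the epoxide are cut to the E C4=C5 alkene of 23. The forward step must choose this alkene over C1=C10 and the angelate alkene, and must choose the face. A hydroxyl-directed metal-catalysed epoxidation answers the first point. The ring answers the second: both ring arms (C2 and C7) lie on one face of the alkene and both oxygens on the other.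

**23 to 20.** The C6 PMB ether, the C3 angelate and the C3 silyl ether are removed in that order, through 22 and 21. The angelate is installed before the epoxide exists, so no alkoxide is ever generated next to the epoxide. The PMB group is removed oxidatively under neutral conditions, which the ester and the acid-sensitive diene tolerate.

**20 to 19.** The C10–CH3 bond is cut to the enol triflate. The methyl cannot be present earlier because C10 is the carbinol carbon of the rearrangement. A stereoretentive cross-coupling of the regiodefined triflate supplies it.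

**19 to 16 (key disconnection).** C2–C3 is cut and C5–C10 is rejoined. This turns the ten-membered ring into cyclohexanol 16 with a vinyl group on C10 and an E silyl enol ether on C5. The ring, the C3 centre and both alkene geometries then come from one sigmatropic event. The six-membered ring can be built with all substituents equatorial under substrate control from a single stereocentre.

**16 to 13 and 14.** The PMB ether and the C10–vinyl bond are cut, through diol 15. Vinyl addition is run on the free β-hydroxy ketone 13. Its alkoxide cannot be eliminated, and the ether is made only when no enolisable ketone is left.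

**13 to 11.** The C6–O bond and the C5–H bond are cut to dienone 11. Conjugate borylation anti to the isopropyl group, then oxidation with retention, sets C6. C5 is α to the ketone and settles equatorial. An epoxide-opening route to the C5–C4 bond was set aside. Trans-diaxial opening of a C5,C6 epoxide anti to the isopropyl group delivers the nucleophile to C6, because attack at C5 needs an axial isopropyl group.

**11 to 5 and 10.** The C5–C4 bond is cut to iodoenone 5 and alkenylboronate 10. A 2-silyloxyvinyl lithium or copper reagent with the metal anti to oxygen would eliminate silanolate, so boron and palladium are used. The coupling transfers the alkene geometry unchanged.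

**10 to 6.** The C–B and C–H bonds are cut to siloxyalkyne 9, which comes from propyne 6 by acetylide oxidation and O-silylation. Syn hydroboration puts boron on the methyl-bearing carbon, trans to oxygen.

**5 to 1 and 2.** Iodoenone 5 comes from enone 4. Enone 4 is cut at the aldol C=C to keto-aldehyde 3, and 3 at its Michael bond to 1 and 2. One enamine-catalysed step sets the C7 centre, which then controls C6, C5 and C10.

## Alternatives that were turned down

**Alternative 1: ring-closing alkyne metathesis.** The ring is cut at C4–C5, read as a triple bond. A molybdenum alkylidyne catalyst with silanolate ligands would close the open-chain diyne A2 to cycloalkyne A1 with loss of but-2-yne. Hydroxyl-directed trans-hydrostannation and C-methylation would then turn the alkyne into the E trisubstituted alkene.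
- For: A2 is assembled from two fragments whose stereocentres are made by independent reagent-controlled steps. The alkyne is inert to most other chemistry. The C4=C5 geometry is set by a reagent and not by a ring conformation; on modularity and on that point it is stronger than the chosen route.
- Against: A1 is a ten-membered cycloalkyne that also holds an E trisubstituted alkene, so ring strain should favour cyclodimers and oligomers. Both C3 and C6 carry propargylic oxygens that could direct the stannane to either alkyne carbon. Three further steps are needed before the alkene and its methyl group exist.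
- In its place the chosen route forms the ring, C3 and both alkenes in one step without high dilution, and derives all stereocentres from one catalytic step.

**Alternative 2: [2,3]-Wittig ring contraction.** The C6–C7 bond is cut and the ring is enlarged to the thirteen-membered propargyl allyl ether A4. A lithium amide would deprotonate the propargylic carbon, and the [2,3] shift would give cyclodecenynol A3.
- For: A4 should close easily by etherification. The shift forms a ring C–C bond and both the C6 and C7 centres. A3 already has the free C6 hydroxyl wanted for the directed epoxidation; on that point it is ahead of the chosen route, which must unmask it.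
- Against: the base must choose the propargylic over the allylic α-oxy position, and [1,2] shift competes. The 6,7 relationship rests on carrying an open-chain E to anti preference into a macrocycle, with only the remote C3 centre to fix the absolute sense. A3 still needs the alkyne-to-methylalkene sequence of alternative 1, and a selective hydrogenation of the isopropenyl group beside two other alkenes.
- The chosen route sets C3 by chirality transfer within a rigid chair and needs no alkyne or isopropenyl adjustment.

**Alternative 3: Ireland–Claisen ring contraction.** The C7–C8 bond is cut and the ring is enlarged to the fourteen-membered lactone A6. Its silyl ketene acetal would rearrange to the ten-membered acid A5.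
- For: macrolactonisation is dependable. Both trisubstituted alkenes are made beforehand by open-chain olefinations of unambiguous geometry, which is a real advantage over setting them in the ring-forming step.
- Against: A5 carries a carboxyl group that the target lacks. Its radical removal next to two ring alkenes invites transannular cyclisation. The isopropenyl group must again be reduced selectively. The C7 configuration depends on ketene acetal geometry and on a chair or boat choice that is hard to predict in a macrocycle. A6 is a long linear target with C3 and C6 already in place.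
- The chosen route is shorter, and the conformationally defined chair of the oxy-Cope step replaces the uncertain macrocyclic transition state.

Key step: step 10

Remark on the chemistry: the facial sense of the enamine-catalysed Michael addition in step 1 is taken from the usual model (attack on the enamine face remote from the diaryl(silyloxy)methyl group); should it prove opposite, the antipodal catalyst is used.

## Route

Step 1
Reactants: 1 3-methylbutanal; 2 but-3-en-2-one
Product: 3 (2S)-5-oxo-2-(propan-2-yl)hexanal
Conditions: (S)-α,α-diphenylprolinol trimethylsilyl ether (5 mol %), ethyl 3,4-dihydroxybenzoate (20 mol %), neat, 4 °C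
Reagents that add atoms: none
Why: Enamine-catalysed Michael addition; the E enamine of 1 should be attacked by the hydrogen-bond-activated enone on its unshielded face, which sets the future C7 centre as S.

Step 2
Reactants: 3 (2S)-5-oxo-2-(propan-2-yl)hexanal
Product: 4 (4S)-4-(propan-2-yl)cyclohex-2-en-1-one
Conditions: LiOH, i-PrOH, rt
Reagents that add atoms: none
Why: Intramolecular aldol condensation of the methyl ketone onto the aldehyde closes the six-membered enone; the mild base and fast ring closure should limit epimerisation of the aldehyde α-centre.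

Step 3
Reactants: 4 (4S)-4-(propan-2-yl)cyclohex-2-en-1-one
Product: 5 (4S)-2-iodo-4-(propan-2-yl)cyclohex-2-en-1-one
Conditions: I2, pyridine, CH2Cl2, 0 °C → rt
Reagents that add atoms: iodine II
Why: α-Iodination of an enone by conjugate addition of pyridine, iodination of the enolate and elimination; the γ-stereocentre is not touched.

Step 4
Reactants: 6 propyne
Product: 9 TIPS prop-1-yn-1-yl ether [tri(propan-2-yl)(prop-1-yn-1-yloxy)silane], via prop-1-ynyllithium 7 (not isolated), via lithium prop-1-yn-1-olate 8 (not isolated)
Conditions: n-BuLi, THF, −78 °C; LiOOt-Bu (from t-BuOOH, LiN(SiMe3)2), −78 → 0 °C; i-Pr3SiOTf, −78 °C → rt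
Reagents that add atoms: tert-butyl hydroperoxide CC(C)(C)OO; triisopropylsilyl trifluoromethanesulfonate CC(C)[Si](OS(=O)(=O)C(F)(F)F)(C(C)C)C(C)C; n-butyllithium [Li]CCCC (lithium of 7 and 8 only)
Why: Oxidation of a lithium acetylide by a lithium alkyl peroxide gives the ynolate, and the bulky silyl triflate should react at oxygen to give the siloxyalkyne (ynolate O-silylation).

Step 5
Reactants: 9 TIPS prop-1-yn-1-yl ether
Product: 10 {[(1Z)-2-(pinB)prop-1-en-1-yl]oxy}TIPS-silane (boron trans to oxygen)
Conditions: pinacolborane, Cp2Zr(H)Cl (5 mol %), Et3N (10 mol %), CH2Cl2, rt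
Reagents that add atoms: pinacolborane B1OC(C)(C)C(C)(C)O1
Why: Zirconium-catalysed syn hydroboration of an ynol ether; polarisation of the alkyne and the bulk of the silyloxy group should both send hydride to the oxygen-bearing carbon and boron to the methyl-bearing carbon, and syn addition then places boron trans to oxygen.

Step 6
Reactants: 5 (4S)-2-iodo-4-(propan-2-yl)cyclohex-2-en-1-one; 10 {[(1Z)-2-(pinB)prop-1-en-1-yl]oxy}TIPS-silane
Product: 11 (4S)-4-(propan-2-yl)-2-[(1E)-1-(TIPS-oxy)prop-1-en-2-yl]cyclohex-2-en-1-one
Conditions: Pd(dppf)Cl2 (5 mol %), K3PO4, THF/H2O, rt → 40 °C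
Reagents that add atoms: none
Why: Suzuki–Miyaura coupling of a reactive 2-iodoenone with an alkenylboronate; it proceeds with retention, so the ring carbon ends trans to the silyloxy group (E enol ether).

Step 7
Reactants: 11 (4S)-4-(propan-2-yl)-2-[(1E)-1-(TIPS-oxy)prop-1-en-2-yl]cyclohex-2-en-1-one
Product: 13 (2R,3S,4S)-3-hydroxy-4-(propan-2-yl)-2-[(1E)-1-(TIPS-oxy)prop-1-en-2-yl]cyclohexan-1-one, via 3-boryl ketone 12 (not isolated)
Conditions: CuCl (5 mol %), DPEphos (5 mol %), NaOt-Bu (10 mol %), B2pin2, MeOH (2 equiv), THF, rt; then NaBO3·4H2O, THF/H2O, 0 °C → rt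
Reagents that add atoms: sodium perborate [Na+].[O-]B1OO1 (oxygen of 13); bis(pinacolato)diboron CC1(C)OB(OC1(C)C)B1OC(C)(C)C(C)(C)O1 (boron of 12 only)
Why: Copper-catalysed conjugate borylation should deliver boron to the β-carbon anti to the adjacent isopropyl group, and perborate oxidation replaces boron by hydroxyl with retention, so C6–O is trans to isopropyl. Methanol protonates the enolate at the α-carbon, which is epimerisable and should settle with the alkenyl group equatorial, trans to the hydroxyl.

Step 8
Reactants: 13 (2R,3S,4S)-3-hydroxy-4-(propan-2-yl)-2-[(1E)-1-(TIPS-oxy)prop-1-en-2-yl]cyclohexan-1-one; 14 vinylmagnesium bromide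
Product: 15 (1R,2R,3S,4S)-1-ethenyl-4-(propan-2-yl)-2-[(1E)-1-(TIPS-oxy)prop-1-en-2-yl]cyclohexane-1,3-diol
Conditions: CeCl3 (dried), 14 (3.5 equiv), THF, −78 → −40 °C
Reagents that add atoms: none
Why: Organocerium 1,2-addition; the first equivalent turns the hydroxyl into an alkoxide that cannot be eliminated, and cerium suppresses enolisation. Equatorial attack, favoured for a vinyl nucleophile next to an equatorial α-substituent, should give the axial alcohol with vinyl trans to the C5 alkenyl group (C10 R).

Step 9
Reactants: 15 (1R,2R,3S,4S)-1-ethenyl-4-(propan-2-yl)-2-[(1E)-1-(TIPS-oxy)prop-1-en-2-yl]cyclohexane-1,3-diol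
Product: 16 (1R,2R,3S,4S)-1-ethenyl-3-(PMB-oxy)-4-(propan-2-yl)-2-[(1E)-1-(TIPS-oxy)prop-1-en-2-yl]cyclohexan-1-ol
Conditions: NaH (1.1 equiv), 4-MeOC6H4CH2Cl, n-Bu4NI (cat.), THF, 0 °C → rt
Reagents that add atoms: 4-methoxybenzyl chloride COc1ccc(CCl)cc1
Why: Williamson etherification; the secondary alkoxide should be alkylated far faster than the tertiary allylic one. A sodium counter-ion without crown ether near 0 °C should not trigger the rearrangement.

Step 10
Reactants: 16 (1R,2R,3S,4S)-1-ethenyl-3-(PMB-oxy)-4-(propan-2-yl)-2-[(1E)-1-(TIPS-oxy)prop-1-en-2-yl]cyclohexan-1-ol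
Product: 19 (3S,4E,6S,7S)-4-methyl-6-(PMB-oxy)-7-(propan-2-yl)-3-(TIPS-oxy)cyclodeca-1(10),4-dien-10-yl trifluoromethanesulfonate (C2 trans to C9; 1(10)Z by the sequence rule), via potassium alkoxide 17 (not isolated), via ring-expanded potassium enolate 18 (not isolated)
Conditions: KH, 18-crown-6, THF, 0 °C → rt; then PhNTf2, −78 → 0 °C
Reagents that add atoms: N-phenylbis(trifluoromethanesulfonimide) O=S(=O)(N(c1ccccc1)S(=O)(=O)C(F)(F)F)C(F)(F)F; potassium hydride [KH] (potassium of 17 and 18 only)
Why: KH with 18-crown-6 gives the dissociated alkoxide 17, whose C5–C10 bond is weakened so that the [3,3] shift should run near room temperature (anionic oxy-Cope rearrangement; the closest known class is the ring expansion of trans-1,2-dialkenylcyclohexanols to E-cyclodec-5-enone enolates with enolate trapping in the same flask). The ten-membered ring is not closed end to end but arises by four-carbon ring expansion: C2–C3 forms across a six-centre chair while the cyclohexane bond C5–C10 breaks. In 16 both alkenyl groups are equatorial and the alkoxide is axial, which fixes the chair and puts C9 and C6 equatorial on it, so C1=C10 emerges with C2 trans to C9 and C4=C5 as the E alkene. The new C3 centre is set by chirality transfer from C5 and C10 through that chair: in the E enol ether the silyloxy group is trans to C5 and therefore equatorial, which translates into 3S, whereas the Z isomer would give 3R. C6 and C7 pass through unchanged. The step needs chair over boat, a regiospecific C1,C10 enolate and sulfonylation at oxygen; the all-equatorial substrate secures the first, the absence of a proton source after complete alkoxide formation the second, and the potassium enolate with PhNTf2 at low temperature the third. The E enol ether also keeps silicon out of reach of the alkoxide, so silyl transfer should not compete.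

Step 11
Reactants: 19 (3S,4E,6S,7S)-4-methyl-6-(PMB-oxy)-7-(propan-2-yl)-3-(TIPS-oxy)cyclodeca-1(10),4-dien-10-yl trifluoromethanesulfonate
Product: 20 (1(10)E,3S,4E,6S,7S)-4,10-dimethyl-6-(PMB-oxy)-7-(propan-2-yl)-3-(TIPS-oxy)cyclodeca-1(10),4-diene
Conditions: MeMgBr, Fe(acac)3 (5 mol %), THF/NMP, −30 °C
Reagents that add atoms: methylmagnesium bromide C[Mg]Br
Why: Iron-catalysed cross-coupling of an alkenyl triflate with a methyl Grignard reagent; it is fast at low temperature, retains the alkene geometry and tolerates the silyl and benzyl ethers.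

Step 12
Reactants: 20 (1(10)E,3S,4E,6S,7S)-4,10-dimethyl-6-(PMB-oxy)-7-(propan-2-yl)-3-(TIPS-oxy)cyclodeca-1(10),4-diene
Product: 21 (1(10)E,3S,4E,6S,7S)-4,10-dimethyl-6-(PMB-oxy)-7-(propan-2-yl)cyclodeca-1(10),4-dien-3-ol
Conditions: n-Bu4NF, THF, 0 °C → rt
Reagents that add atoms: none
Why: Fluoride cleavage of the secondary allylic silyl ether; the PMB ether and the acid-sensitive diene are not affected under these non-acidic conditions.

Step 13
Reactants: 21 (1(10)E,3S,4E,6S,7S)-4,10-dimethyl-6-(PMB-oxy)-7-(propan-2-yl)cyclodeca-1(10),4-dien-3-ol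
Product: 22 (1(10)E,3S,4E,6S,7S)-4,10-dimethyl-6-(PMB-oxy)-7-(propan-2-yl)cyclodeca-1(10),4-dien-3-yl (2Z)-2-methylbut-2-enoate
Conditions: LiN(SiMe3)2, THF, −78 °C; angelic anhydride, −78 → 0 °C
Reagents that add atoms: angelic anhydride C/C=C(/C)C(=O)OC(=O)/C(C)=C\C
Why: Acylation of the lithium alkoxide with the anhydride; no nucleophilic catalyst and no heating are used, which should avoid Z to E isomerisation of the angelate and Cope rearrangement of the diene.

Step 14
Reactants: 22 (1(10)E,3S,4E,6S,7S)-4,10-dimethyl-6-(PMB-oxy)-7-(propan-2-yl)cyclodeca-1(10),4-dien-3-yl (2Z)-2-methylbut-2-enoate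
Product: 23 (1(10)E,3S,4E,6S,7S)-6-hydroxy-4,10-dimethyl-7-(propan-2-yl)cyclodeca-1(10),4-dien-3-yl (2Z)-2-methylbut-2-enoate
Conditions: DDQ, CH2Cl2/pH 7 buffer, 0 °C
Reagents that add atoms: none
Why: Oxidative cleavage of the 4-methoxybenzyl ether by hydride abstraction and hydrolysis; the buffer keeps the medium neutral for the diene.

Step 15
Reactants: 23 (1(10)E,3S,4E,6S,7S)-6-hydroxy-4,10-dimethyl-7-(propan-2-yl)cyclodeca-1(10),4-dien-3-yl (2Z)-2-methylbut-2-enoate
Product: 24 (1(10)E,3S,4R,5R,6S,7S)-4,5-epoxy-6-hydroxy-4,10-dimethyl-7-(propan-2-yl)cyclodec-1(10)-en-3-yl (2Z)-2-methylbut-2-enoate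
Conditions: VO(acac)2 (5 mol %), t-BuOOH, CH2Cl2, 0 °C → rt
Reagents that add atoms: tert-butyl hydroperoxide CC(C)(C)OO
Why: Hydroxyl-directed vanadium-catalysed epoxidation selects the allylic C4=C5 alkene over C1=C10 and the electron-poor angelate. With C6–H eclipsing the alkene plane next to the C4 methyl, the ring arms C2 and C7 lie on one face and the C6 hydroxyl on the other, open face, so delivery there should give the 4R,5R epoxide.

Step 16
Reactants: 24 (1(10)E,3S,4R,5R,6S,7S)-4,5-epoxy-6-hydroxy-4,10-dimethyl-7-(propan-2-yl)cyclodec-1(10)-en-3-yl (2Z)-2-methylbut-2-enoate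
Product: 25 (1(10)E,3S,4R,5R,6S,7S)-6-acetoxy-4,5-epoxy-4,10-dimethyl-7-(propan-2-yl)cyclodec-1(10)-en-3-yl (2Z)-2-methylbut-2-enoate
Conditions: Ac2O, pyridine, DMAP (cat.), CH2Cl2, 0 °C → rt
Reagents that add atoms: acetic anhydride CC(=O)OC(C)=O
Why: Acylation of the secondary alcohol under mild basic conditions; the epoxide and the angelate should survive.

## Compound list

1 | 3-methylbutanal | CC(C)CC=O | starting material
2 | but-3-en-2-one (methyl vinyl ketone) | CC(=O)C=C | starting material
3 | (2S)-5-oxo-2-(propan-2-yl)hexanal | O=C[C@H](C(C)C)CCC(C)=O | intermediate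
4 | (4S)-4-(propan-2-yl)cyclohex-2-en-1-one | O=C1CC[C@@H](C(C)C)C=C1 | intermediate
5 | (4S)-2-iodo-4-(propan-2-yl)cyclohex-2-en-1-one | O=C1CC[C@@H](C(C)C)C=C1I | intermediate
6 | propyne | CC#C | starting material
7 | prop-1-ynyllithium | [Li]C#CC | intermediate
8 | lithium prop-1-yn-1-olate | [Li+].[O-]C#CC | intermediate
9 | tri(propan-2-yl)(prop-1-yn-1-yloxy)silane | CC#CO[Si](C(C)C)(C(C)C)C(C)C | intermediate
10 | {[(1Z)-2-(4,4,5,5-tetramethyl-1,3,2-dioxaborolan-2-yl)prop-1-en-1-yl]oxy}tri(propan-2-yl)silane (boron trans to oxygen) | C/C(=C\O[Si](C(C)C)(C(C)C)C(C)C)B1OC(C)(C)C(C)(C)O1 | intermediate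
11 | (4S)-4-(propan-2-yl)-2-[(1E)-1-(TIPS-oxy)prop-1-en-2-yl]cyclohex-2-en-1-one | O=C1CC[C@@H](C(C)C)C=C1/C(C)=C/O[Si](C(C)C)(C(C)C)C(C)C | intermediate
12 | (2S,3S,4R)-4-(propan-2-yl)-3-(4,4,5,5-tetramethyl-1,3,2-dioxaborolan-2-yl)-2-[(1E)-1-(TIPS-oxy)prop-1-en-2-yl]cyclohexan-1-one (boryl group trans to both neighbours) | O=C1CC[C@@H](C(C)C)[C@H](B2OC(C)(C)C(C)(C)O2)[C@H]1/C(C)=C/O[Si](C(C)C)(C(C)C)C(C)C | intermediate
13 | (2R,3S,4S)-3-hydroxy-4-(propan-2-yl)-2-[(1E)-1-(TIPS-oxy)prop-1-en-2-yl]cyclohexan-1-one | O=C1CC[C@@H](C(C)C)[C@H](O)[C@H]1/C(C)=C/O[Si](C(C)C)(C(C)C)C(C)C | intermediate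
14 | vinylmagnesium bromide | C=C[Mg]Br | starting material
15 | (1R,2R,3S,4S)-1-ethenyl-4-(propan-2-yl)-2-[(1E)-1-(TIPS-oxy)prop-1-en-2-yl]cyclohexane-1,3-diol | O[C@@]1(C=C)CC[C@@H](C(C)C)[C@H](O)[C@H]1/C(C)=C/O[Si](C(C)C)(C(C)C)C(C)C | intermediate
16 | (1R,2R,3S,4S)-1-ethenyl-3-(PMB-oxy)-4-(propan-2-yl)-2-[(1E)-1-(TIPS-oxy)prop-1-en-2-yl]cyclohexan-1-ol (axial hydroxyl, all other substituents equatorial) | O[C@@]1(C=C)CC[C@@H](C(C)C)[C@H](OCc2ccc(OC)cc2)[C@H]1/C(C)=C/O[Si](C(C)C)(C(C)C)C(C)C | intermediate
17 | potassium alkoxide of 16 | [K+].[O-][C@@]1(C=C)CC[C@@H](C(C)C)[C@H](OCc2ccc(OC)cc2)[C@H]1/C(C)=C/O[Si](C(C)C)(C(C)C)C(C)C | intermediate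
18 | potassium (3S,4E,6S,7S)-4-methyl-6-(PMB-oxy)-7-(propan-2-yl)-3-(TIPS-oxy)cyclodeca-1(10),4-dien-10-olate (C2 trans to C9) | C1[C@@H](C(C)C)[C@H](OCc2ccc(OC)cc2)/C=C(\C)[C@@H](O[Si](C(C)C)(C(C)C)C(C)C)C/C=C(\[O-])C1.[K+] | intermediate
19 | (3S,4E,6S,7S)-4-methyl-6-(PMB-oxy)-7-(propan-2-yl)-3-(TIPS-oxy)cyclodeca-1(10),4-dien-10-yl trifluoromethanesulfonate (C2 trans to C9; 1(10)Z by the sequence rule) | C1[C@@H](C(C)C)[C@H](OCc2ccc(OC)cc2)/C=C(\C)[C@@H](O[Si](C(C)C)(C(C)C)C(C)C)C/C=C(\OS(=O)(=O)C(F)(F)F)C1 | intermediate
20 | (1(10)E,3S,4E,6S,7S)-4,10-dimethyl-6-(PMB-oxy)-7-(propan-2-yl)-3-(TIPS-oxy)cyclodeca-1(10),4-diene | C1[C@@H](C(C)C)[C@H](OCc2ccc(OC)cc2)/C=C(\C)[C@@H](O[Si](C(C)C)(C(C)C)C(C)C)C/C=C(\C)C1 | intermediate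
21 | (1(10)E,3S,4E,6S,7S)-4,10-dimethyl-6-(PMB-oxy)-7-(propan-2-yl)cyclodeca-1(10),4-dien-3-ol | C1[C@@H](C(C)C)[C@H](OCc2ccc(OC)cc2)/C=C(\C)[C@@H](O)C/C=C(\C)C1 | intermediate
22 | (1(10)E,3S,4E,6S,7S)-4,10-dimethyl-6-(PMB-oxy)-7-(propan-2-yl)cyclodeca-1(10),4-dien-3-yl (2Z)-2-methylbut-2-enoate | C1[C@@H](C(C)C)[C@H](OCc2ccc(OC)cc2)/C=C(\C)[C@@H](OC(=O)/C(C)=C\C)C/C=C(\C)C1 | intermediate
23 | (1(10)E,3S,4E,6S,7S)-6-hydroxy-4,10-dimethyl-7-(propan-2-yl)cyclodeca-1(10),4-dien-3-yl (2Z)-2-methylbut-2-enoate | C1[C@@H](C(C)C)[C@H](O)/C=C(\C)[C@@H](OC(=O)/C(C)=C\C)C/C=C(\C)C1 | intermediate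
24 | (1(10)E,3S,4R,5R,6S,7S)-4,5-epoxy-6-hydroxy-4,10-dimethyl-7-(propan-2-yl)cyclodec-1(10)-en-3-yl (2Z)-2-methylbut-2-enoate | C/C=C(/C)C(=O)O[C@H]1C/C=C(\C)CC[C@@H](C(C)C)[C@H](O)[C@H]2O[C@]12C | intermediate
25 | (1(10)E,3S,4R,5R,6S,7S)-6-acetoxy-4,5-epoxy-4,10-dimethyl-7-(propan-2-yl)cyclodec-1(10)-en-3-yl (2Z)-2-methylbut-2-enoate (CNP0180504.4) | C/C=C(/C)C(=O)O[C@H]1C/C=C(\C)CC[C@@H](C(C)C)[C@H](OC(C)=O)[C@H]2O[C@]12C | target

## Step count and risks

Total step count: 16. Longest linear sequence: 14 steps (steps 1–3 and 6–16); steps 4 and 5 form the two-step side branch to boronate 10.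

**Step 10 (key step).** The silyloxy donor at the migrating terminus may slow the [3,3] shift, which leaves time for proton transfer to move the enolate toward C9. The potassium enolate may also take up the sulfonyl group sluggishly or at carbon. Either would cost the regiochemistry or geometry of the C1=C10 unit. Fallback: from 16 the rearrangement is run in the same way but the enolate is quenched with diethyl chlorophosphate, a small and fast oxygen-selective electrophile. This gives the enol diethyl phosphate F1, which is robust enough to purify. Kumada coupling of F1 with MeMgBr under Ni(acac)2 catalysis then installs the C10 methyl and rejoins the route at 20.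

**Step 7.** The β-carbon of 11 is also the terminus of a siloxydiene, so conjugate addition of the boryl-copper species may be slow. The resulting dienolate could be protonated at the remote carbon. The β-hydroxy ketone could lose water during the oxidative work-up. Fallback: from 11, nucleophilic epoxidation with t-BuOOH and DBU should add the peroxide anti to the isopropyl group and give the epoxy ketone F2. SmI2 in THF/MeOH at −90 °C then cleaves the α C–O bond reductively, and protonation of the samarium enolate returns to 13.

**Step 8.** Axial approach of the vinyl nucleophile would give the C10 epimer. The unprotected magnesium aldolate may enolise or fragment by retro-aldol cleavage before addition is complete. Fallback: from 13 the hydroxyl is masked with Me3SiCl and imidazole as the trimethylsilyl ether F3. CeCl3-mediated addition of 14 to this neutral ketone gives the tertiary alcohol F4, and K2CO3 in MeOH removes the labile silyl group to return to 15.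

**Step 5.** Hydride may be delivered to the wrong alkyne carbon under zirconium catalysis, or the siloxyalkyne may decompose at the metal. Fallback: from 9, uncatalysed hydroboration with dicyclohexylborane puts the electrophilic boron on the nucleophilic methyl-bearing carbon of the ynol ether. The resulting dicyclohexyl[(1Z)-1-(TIPS-oxy)prop-1-en-2-yl]borane F5 is coupled without isolation with 5 under Pd(PPh3)4 and aqueous NaOH, and the route is rejoined at 11.

**Step 15.** The ring holds the O–C6–C5=C4 dihedral angle away from the value that the vanadium ester prefers. Epoxidation may then be slow enough for oxidation of the allylic alcohol to the enone to compete, or facial selectivity may be poor if the alkene flips through the ring. Fallback: from 21 the epoxidation is directed by the C3 hydroxyl, which lies on the same open face and is attached to the fully substituted alkene carbon (VO(acac)2, t-BuOOH). This gives the epoxy alcohol F6. Acylation of its lithium alkoxide with angelic anhydride at −78 °C gives the epoxy angelate F7, and DDQ removes the PMB group to rejoin the route at 24.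

**Step 13.** The hindered alkoxide may acylate slowly, and the angelate may isomerise to the E ester under basic conditions. Fallback: from 21 the alcohol is esterified with 2-[bis(2,2,2-trifluoroethoxy)phosphoryl]propanoic acid and a carbodiimide to the phosphonate ester F8. Still–Gennari olefination with acetaldehyde (KN(SiMe3)2, 18-crown-6, THF, −78 °C) then builds the Z alkene of the angelate directly and rejoins the route at 22.

## Further compounds

F1 | step 10 | (3S,4E,6S,7S)-4-methyl-6-(PMB-oxy)-7-(propan-2-yl)-3-(TIPS-oxy)cyclodeca-1(10),4-dien-10-yl diethyl phosphate (C2 trans to C9) | C1[C@@H](C(C)C)[C@H](OCc2ccc(OC)cc2)/C=C(\C)[C@@H](O[Si](C(C)C)(C(C)C)C(C)C)C/C=C(\OP(=O)(OCC)OCC)C1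
F2 | step 7 | 2,3-epoxy-4-(propan-2-yl)-2-[(1E)-1-(TIPS-oxy)prop-1-en-2-yl]cyclohexan-1-one, epoxide anti to the isopropyl group | O=C1CC[C@@H](C(C)C)[C@@H]2O[C@]12/C(C)=C/O[Si](C(C)C)(C(C)C)C(C)C
F3 | step 8 | trimethylsilyl ether of 13 | O=C1CC[C@@H](C(C)C)[C@H](O[Si](C)(C)C)[C@H]1/C(C)=C/O[Si](C(C)C)(C(C)C)C(C)C
F4 | step 8 | 3-O-trimethylsilyl ether of 15 | O[C@@]1(C=C)CC[C@@H](C(C)C)[C@H](O[Si](C)(C)C)[C@H]1/C(C)=C/O[Si](C(C)C)(C(C)C)C(C)C
F5 | step 5 | dicyclohexyl[(1Z)-1-(TIPS-oxy)prop-1-en-2-yl]borane (boron trans to oxygen) | C/C(=C\O[Si](C(C)C)(C(C)C)C(C)C)B(C1CCCCC1)C1CCCCC1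
F6 | step 15 | (1(10)E,3S,4R,5R,6S,7S)-4,5-epoxy-4,10-dimethyl-6-(PMB-oxy)-7-(propan-2-yl)cyclodec-1(10)-en-3-ol | O[C@H]1C/C=C(\C)CC[C@@H](C(C)C)[C@H](OCc2ccc(OC)cc2)[C@H]2O[C@]12C
F7 | step 15 | (1(10)E,3S,4R,5R,6S,7S)-4,5-epoxy-4,10-dimethyl-6-(PMB-oxy)-7-(propan-2-yl)cyclodec-1(10)-en-3-yl (2Z)-2-methylbut-2-enoate | C/C=C(/C)C(=O)O[C@H]1C/C=C(\C)CC[C@@H](C(C)C)[C@H](OCc2ccc(OC)cc2)[C@H]2O[C@]12C
F8 | step 13 | (1(10)E,3S,4E,6S,7S)-4,10-dimethyl-6-(PMB-oxy)-7-(propan-2-yl)cyclodeca-1(10),4-dien-3-yl 2-[bis(2,2,2-trifluoroethoxy)phosphoryl]propanoate (phosphonate α-carbon unassigned) | C1[C@@H](C(C)C)[C@H](OCc2ccc(OC)cc2)/C=C(\C)[C@@H](OC(=O)C(C)P(=O)(OCC(F)(F)F)OCC(F)(F)F)C/C=C(\C)C1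
A1 | alternative 1 | (1(10)E,3S,6S,7S)-10-methyl-7-(propan-2-yl)-6-(TBS-oxy)-3-(TES-oxy)cyclodec-1(10)-en-4-yne (target numbering) | C1[C@@H](C(C)C)[C@H](O[Si](C)(C)C(C)(C)C)C#C[C@@H](O[Si](CC)(CC)CC)C/C=C(\C)C1
A2 | alternative 1 | (4S,6E,10S,11S)-7-methyl-10-(propan-2-yl)-11-(TBS-oxy)-4-(TES-oxy)tetradec-6-ene-2,12-diyne | CC#C[C@@H](O[Si](CC)(CC)CC)C/C=C(\C)CC[C@@H](C(C)C)[C@H](O[Si](C)(C)C(C)(C)C)C#CC
A3 | alternative 2 | (1(10)E,3S,6S,7S)-10-methyl-7-(prop-1-en-2-yl)-3-(TIPS-oxy)cyclodec-1(10)-en-4-yn-6-ol (target numbering) | C1[C@@H](C(C)=C)[C@H](O)C#C[C@@H](O[Si](C(C)C)(C(C)C)C(C)C)C/C=C(\C)C1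
A4 | alternative 2 | (3E,7E,10S)-3,7-dimethyl-10-(TIPS-oxy)-1-oxacyclotrideca-3,7-dien-11-yne (allyl alkene geometry assumed E) | C1OC/C(C)=C/CC/C(C)=C/C[C@H](O[Si](C(C)C)(C(C)C)C(C)C)C#C1
A5 | alternative 3 | (1(10)E,3S,4E,6R,7S)-4,10-dimethyl-3-(PMB-oxy)-7-(prop-1-en-2-yl)-6-(TBS-oxy)cyclodeca-1(10),4-diene-8-carboxylic acid (target numbering; C8 arbitrary) | OC(=O)[C@@H]1[C@@H](C(C)=C)[C@H](O[Si](C)(C)C(C)(C)C)/C=C(\C)[C@@H](OCc2ccc(OC)cc2)C/C=C(\C)C1
A6 | alternative 3 | (5E,8S,9E,11S,12E)-5,9,13-trimethyl-8-(PMB-oxy)-11-(TBS-oxy)-1-oxacyclotetradeca-5,9,12-trien-2-one (allyl alkene geometry assumed E) | O=C1CC/C(C)=C/C[C@H](OCc2ccc(OC)cc2)/C(C)=C/[C@@H](O[Si](C)(C)C(C)(C)C)/C=C(C)/CO1
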